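The skeleton is cut between C1 of the guaiacyl ring (ring A) and the benzylic carbinol carbon C7. In the forward sense an aryl Grignard reagent (ring A, phenol silylated) adds to an enantiopure (S)-2-aryloxy-3-silyloxypropanal that already carries the complete sinapyl ether unit (ring B) and the C8 centre, set earlier by Mitsunobu inversion of a D-glycerate. The step exploits the C8 aryl-ether oxygen, flanked by an ortho-methoxy group of ring B, next to the C7 carbonyl: magnesium chelation between these oxygens fixes the face of attack, so one operation forms the C1–C7 bond and the (7S) carbinol of the threo-(7S,8S) array. Global desilylation then gives the target.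

Key step: step 6

Remark: lignan numbering is used (C7 benzylic carbinol carbon, C8 aryloxy-bearing carbon, C9 the CH2OH carbon; ring A guaiacyl, ring B sinapyl), and sinapyl alcohol and methyl (R)-glycerate are taken as purchased; TBDPS = tert-butyldiphenylsilyl, TBS = tert-butyldimethylsilyl.

Step 1
Reactants: 1 sinapyl alcohol, (E)-4-(3-hydroxyprop-1-en-1-yl)-2,6-dimethoxyphenol
Product: 2 (E)-4-[3-(TBDPS-oxy)prop-1-en-1-yl]-2,6-dimethoxyphenol
Conditions: TBDPSCl (1.05 equiv), imidazole, CH2Cl2, 0 °C
Reagents that add atoms: tert-butyl(chloro)diphenylsilane (TBDPSCl), CC(C)(C)[Si](Cl)(c1ccccc1)c1ccccc1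
Why: Imidazole-promoted silyl ether formation; the unhindered primary allylic alcohol should react with the bulky silyl chloride much faster than the phenol flanked by two ortho-methoxy groups.

Step 2
Reactants: 3 methyl (R)-2,3-dihydroxypropanoate (methyl D-glycerate)
Product: 4 methyl (R)-3-(TBDPS-oxy)-2-hydroxypropanoate
Conditions: TBDPSCl (1.0 equiv), imidazole, CH2Cl2, 0 °C
Reagents that add atoms: tert-butyl(chloro)diphenylsilane (TBDPSCl), CC(C)(C)[Si](Cl)(c1ccccc1)c1ccccc1
Why: Regioselective silyl ether formation; the bulky silyl chloride should discriminate the primary from the secondary hydroxyl, and the C2 stereocentre is not touched.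

Step 3
Reactants: 2 (E)-4-[3-(TBDPS-oxy)prop-1-en-1-yl]-2,6-dimethoxyphenol; 4 methyl (R)-3-(TBDPS-oxy)-2-hydroxypropanoate
Product: 5 methyl (S)-3-(TBDPS-oxy)-2-{4-[(E)-3-(TBDPS-oxy)prop-1-en-1-yl]-2,6-dimethoxyphenoxy}propanoate
Conditions: PPh3, DIAD, THF, 0 °C to rt
Reagents that add atoms: none
Why: Mitsunobu etherification; the phenol (pKa about 10) should displace the alkoxyphosphonium ion next to the ester by SN2 with inversion, turning (R)-4 into the (S)-aryl ether that becomes C8.

Step 4
Reactants: 5 methyl (S)-3-(TBDPS-oxy)-2-{4-[(E)-3-(TBDPS-oxy)prop-1-en-1-yl]-2,6-dimethoxyphenoxy}propanoate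
Product: 6 (S)-3-(TBDPS-oxy)-2-{4-[(E)-3-(TBDPS-oxy)prop-1-en-1-yl]-2,6-dimethoxyphenoxy}propanal
Conditions: i-Bu2AlH (1.1 equiv), CH2Cl2, −78 °C; MeOH, then aq. potassium sodium tartrate (KNaC4H4O6); used crude at once
Reagents that add atoms: none
Why: Partial ester reduction with i-Bu2AlH; the α-aryloxy oxygen stabilises the tetrahedral aluminium hemiacetal at −78 °C so the aldehyde appears only on work-up, and the non-basic conditions should leave the α-stereocentre intact.

Step 5
Reactants: 7 4-bromo-2-methoxyphenol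
Product: 8 (4-bromo-2-methoxyphenoxy)(tert-butyl)dimethylsilane
Conditions: TBSCl, imidazole, DMF, rt
Reagents that add atoms: tert-butyl(chloro)dimethylsilane (TBSCl), CC(C)(C)[Si](C)(C)Cl
Why: Imidazole-promoted phenol silylation masks the acidic OH so that the aryl bromide can be turned into a Grignard reagent.

Step 6
Reactants: 6 (S)-3-(TBDPS-oxy)-2-{4-[(E)-3-(TBDPS-oxy)prop-1-en-1-yl]-2,6-dimethoxyphenoxy}propanal; 8 (4-bromo-2-methoxyphenoxy)(tert-butyl)dimethylsilane
Product: 10 (1S,2S)-1-[4-(TBS-oxy)-3-methoxyphenyl]-3-(TBDPS-oxy)-2-{4-[(E)-3-(TBDPS-oxy)prop-1-en-1-yl]-2,6-dimethoxyphenoxy}propan-1-ol, via arylmagnesium bromide 9 (not isolated)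
Conditions: 8, Mg turnings, I2 (cat.), THF, 45 °C; then added slowly (1.5 equiv) to 6 precomplexed with MgBr2·OEt2 (2 equiv) in CH2Cl2, −78 °C; sat. aq. NH4Cl at −78 °C
Reagents that add atoms: none
Why: Grignard 1,2-addition to an aldehyde under Cram-chelate control, the closest known reaction type being chelation-controlled organomagnesium addition to α-alkoxy aldehydes in CH2Cl2 with MgBr2·OEt2. Divalent magnesium is held between the C7 carbonyl oxygen and the C8 aryl-ether oxygen (a five-membered chelate, reinforced by an ortho-methoxy oxygen of ring B), which locks the C7–C8 rotamer with C=O and C8–O syn-periplanar. The aryl group of 9 then attacks C7 from the face of the small C8–H, away from the CH2OTBDPS arm, so the existing (S)-C8 centre sets the new C7 centre as (S) and gives the threo-(7S,8S) array; no ring is closed. The selectivity needed is facial (chelate against the open polar Felkin–Anh mode, which would give the erythro epimer); it is secured by precomplexation in a non-coordinating solvent, by the bulky non-chelating TBDPS ether on the C9 oxygen and by the low temperature. Fast addition at −78 °C should outrun enolisation of the α-aryloxy aldehyde, and the aldehyde is the only electrophile present.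

Step 7
Reactants: 10 (1S,2S)-1-[4-(TBS-oxy)-3-methoxyphenyl]-3-(TBDPS-oxy)-2-{4-[(E)-3-(TBDPS-oxy)prop-1-en-1-yl]-2,6-dimethoxyphenoxy}propan-1-ol
Product: 11 (1S,2S)-1-(4-hydroxy-3-methoxyphenyl)-2-{4-[(E)-3-hydroxyprop-1-en-1-yl]-2,6-dimethoxyphenoxy}propane-1,3-diol (target)
Conditions: Bu4NF (5 equiv), AcOH (5 equiv), THF, 0 °C to rt
Reagents that add atoms: none
Why: Fluoride-mediated desilylation; acetic-acid-buffered Bu4NF should cleave the aryl TBS ether and both primary TBDPS ethers without base-induced quinone methide formation or epimerisation at the benzylic C7.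

Compound list
1 | sinapyl alcohol, (E)-4-(3-hydroxyprop-1-en-1-yl)-2,6-dimethoxyphenol | COc1cc(/C=C/CO)cc(OC)c1O | starting material
2 | (E)-4-[3-(tert-butyldiphenylsilyloxy)prop-1-en-1-yl]-2,6-dimethoxyphenol | COc1cc(/C=C/CO[Si](c2ccccc2)(c2ccccc2)C(C)(C)C)cc(OC)c1O | intermediate
3 | methyl (R)-2,3-dihydroxypropanoate (methyl D-glycerate) | COC(=O)[C@H](O)CO | starting material
4 | methyl (R)-3-(tert-butyldiphenylsilyloxy)-2-hydroxypropanoate | COC(=O)[C@H](O)CO[Si](c1ccccc1)(c1ccccc1)C(C)(C)C | intermediate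
5 | methyl (S)-3-(tert-butyldiphenylsilyloxy)-2-{4-[(E)-3-(tert-butyldiphenylsilyloxy)prop-1-en-1-yl]-2,6-dimethoxyphenoxy}propanoate | COC(=O)[C@@H](Oc1c(OC)cc(/C=C/CO[Si](c2ccccc2)(c2ccccc2)C(C)(C)C)cc1OC)CO[Si](c1ccccc1)(c1ccccc1)C(C)(C)C | intermediate
6 | (S)-3-(tert-butyldiphenylsilyloxy)-2-{4-[(E)-3-(tert-butyldiphenylsilyloxy)prop-1-en-1-yl]-2,6-dimethoxyphenoxy}propanal | O=C[C@@H](Oc1c(OC)cc(/C=C/CO[Si](c2ccccc2)(c2ccccc2)C(C)(C)C)cc1OC)CO[Si](c1ccccc1)(c1ccccc1)C(C)(C)C | intermediate
7 | 4-bromo-2-methoxyphenol | COc1cc(Br)ccc1O | starting material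
8 | (4-bromo-2-methoxyphenoxy)(tert-butyl)dimethylsilane | COc1cc(Br)ccc1O[Si](C)(C)C(C)(C)C | intermediate
9 | [4-(tert-butyldimethylsilyloxy)-3-methoxyphenyl]magnesium bromide | COc1cc([Mg]Br)ccc1O[Si](C)(C)C(C)(C)C | intermediate
10 | (1S,2S)-1-[4-(tert-butyldimethylsilyloxy)-3-methoxyphenyl]-3-(tert-butyldiphenylsilyloxy)-2-{4-[(E)-3-(tert-butyldiphenylsilyloxy)prop-1-en-1-yl]-2,6-dimethoxyphenoxy}propan-1-ol | COc1cc([C@H](O)[C@H](CO[Si](c2ccccc2)(c2ccccc2)C(C)(C)C)Oc2c(OC)cc(/C=C/CO[Si](c3ccccc3)(c3ccccc3)C(C)(C)C)cc2OC)ccc1O[Si](C)(C)C(C)(C)C | intermediate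
11 | (1S,2S)-1-(4-hydroxy-3-methoxyphenyl)-2-{4-[(E)-3-hydroxyprop-1-en-1-yl]-2,6-dimethoxyphenoxy}propane-1,3-diol, the threo-(7S,8S) isomer | COc1cc([C@H](O)[C@H](CO)Oc2c(OC)cc(/C=C/CO)cc2OC)ccc1O | target

Total step count: 7. Longest linear sequence: 5 steps (steps 1, 3, 4, 6, 7; equally steps 2, 3, 4, 6, 7).

Steps most likely to fail

1. Step 6. The open polar Felkin–Anh mode may compete with the magnesium chelate, eroding facial selectivity toward the erythro epimer. The basic Grignard reagent may also enolise the α-aryloxy aldehyde, with loss of configuration at C8 or β-elimination. The fallback sets out from ester 5 and bromide 8 and returns at 10, avoiding the labile aldehyde. Ester 5 would be treated with MeNH(OMe)·HCl and i-PrMgCl (THF, −20 °C) to give the Weinreb amide F1. Bromide 8 would be converted with t-BuLi (2 equiv, Et2O, −78 °C) into the aryllithium F2, which should add once to F1 to give the aryl ketone F3. Reduction of F3 with LiBH(s-Bu)3 (THF, −78 °C), a bulky non-chelating hydride that follows the Felkin–Anh mode with hydride anti to the C8 aryloxy group, should give the threo alcohol 10.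

2. Step 3. The SN2 displacement at the alkoxyphosphonium ion by the di-ortho-substituted phenol may be slow, letting elimination or alkylation of the reduced azodicarboxylate take over. The fallback sets out from 4 and 2 and returns at 5. Alcohol 4 would be converted with Tf2O and 2,6-lutidine (CH2Cl2, −78 °C) into the triflate F4. The potassium phenoxide of 2 (K2CO3, MeCN, 0 °C) should then displace the triflate with inversion to give 5.

3. Step 4. The reduction may run on to the primary alcohol, or the configurationally labile aldehyde may epimerise during work-up. The fallback sets out from 5 and returns at 6. Full reduction with LiBH4 (THF, 0 °C) would give the primary alcohol F5. Oxidation with Dess–Martin periodinane buffered with NaHCO3 (CH2Cl2, 0 °C) should then give aldehyde 6 under neutral conditions.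

Further compounds
F1 | step 6 | (S)-3-(tert-butyldiphenylsilyloxy)-2-{4-[(E)-3-(tert-butyldiphenylsilyloxy)prop-1-en-1-yl]-2,6-dimethoxyphenoxy}-N-methoxy-N-methylpropanamide | CON(C)C(=O)[C@@H](Oc1c(OC)cc(/C=C/CO[Si](c2ccccc2)(c2ccccc2)C(C)(C)C)cc1OC)CO[Si](c1ccccc1)(c1ccccc1)C(C)(C)C
F2 | step 6 | [4-(tert-butyldimethylsilyloxy)-3-methoxyphenyl]lithium | COc1cc([Li])ccc1O[Si](C)(C)C(C)(C)C
F3 | step 6 | (S)-1-[4-(tert-butyldimethylsilyloxy)-3-methoxyphenyl]-3-(tert-butyldiphenylsilyloxy)-2-{4-[(E)-3-(tert-butyldiphenylsilyloxy)prop-1-en-1-yl]-2,6-dimethoxyphenoxy}propan-1-one | COc1cc(C(=O)[C@@H](Oc2c(OC)cc(/C=C/CO[Si](c3ccccc3)(c3ccccc3)C(C)(C)C)cc2OC)CO[Si](c2ccccc2)(c2ccccc2)C(C)(C)C)ccc1O[Si](C)(C)C(C)(C)C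
F4 | step 3 | methyl (R)-3-(tert-butyldiphenylsilyloxy)-2-(trifluoromethylsulfonyloxy)propanoate | COC(=O)[C@H](OS(=O)(=O)C(F)(F)F)CO[Si](c1ccccc1)(c1ccccc1)C(C)(C)C
F5 | step 4 | (R)-3-(tert-butyldiphenylsilyloxy)-2-{4-[(E)-3-(tert-butyldiphenylsilyloxy)prop-1-en-1-yl]-2,6-dimethoxyphenoxy}propan-1-ol | OC[C@@H](Oc1c(OC)cc(/C=C/CO[Si](c2ccccc2)(c2ccccc2)C(C)(C)C)cc1OC)CO[Si](c1ccccc1)(c1ccccc1)C(C)(C)C
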